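(All runs are calculated on assumed constants.)

In days and in fractions of the charge, the meeting had one question: how much target Monday's flask holds at its best, and when.

| flask | starting material | precatalyst | remark | time |
|---|---|---|---|---|
| Monday's | 10 mM | 0.19 mM | the very flask that is asked about, followed so far |  |
| Thursday's | 5 mM | 0.19 mM | run made earlier |  |
| flask | 10 mM | 0.19 mM |  | 15 d |

- Monday's (time / d: target / %, starting material / %): 0.333: 29.9, 70.3; 0.833: 48.6, 46.5; 2.50: 44.5, 23.1; 8.00: 21.4, 9.2
- Thursday's (time / d: target / %, starting material / %): 0.333: 29.2, 69.4; 0.833: 48.2, 46.4; 2.50: 42.0, 22.8; 6.00: 20.9, 10.2

(scatter of a reading: 0.3 percentage points)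

- what was read earlier has a scatter of 0.3 percentage points, one standard deviation

1. the best time, 15 d at the latest, for target
2. the amount of target, in percent of the starting material charged, at that time

The kineticist reported that at 2.50 d starting material read 23.1% in Monday's run and 22.8% in Thursday's, from twice the charge, which she read as first order in starting material. The analyst objected that the balance no longer closes: at 8.00 d target plus starting material in Monday's run reads 30.6%, so the rest of the charge stands in something unread.

The minute-taker offered his own reckoning, carrying 69.9% from Monday's last reading as the pair share: the fraction of target in target plus starting material. In Monday's run it had risen from 51.1% at 0.833 d through 65.8% at 2.50 d. He took this as a reversible step approaching a quasi-equilibrium, so that late target is the pair share of whatever remains of the pair, and he committed to a peak in Monday's flask between those two readings.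

The forecast put the best time at 1.4 d (1 d to 1.8 d) and target there at 51% (49.3% to 53.5%), and expected no late recovery, since “the feed has nearly stopped while loss continues”.

The flask gives 51.9% of target at 1.30 d, inside both ranges of the forecast .

    starting material ⇌ target (K = 2.50, k = 8.10 × 10⁻⁴ min⁻¹)
    target + free catalyst ⇌ isomer of the product + free catalyst, rate k2*[free catalyst]*[target] forward; the back reaction follows from the equilibrium constant (K = 8.60, k = 2.10 L mol⁻¹ min⁻¹)
    precatalyst → free catalyst (k = 6.30 × 10⁻⁴ min⁻¹)
    free catalyst + target → spent catalyst (k = 0.0350 L mol⁻¹ min⁻¹)

The relaxation half-life of starting material and target by their step alone, both ways together, is 0.424 d, short against the 15 d allowed, and at that longest time target in this flask is made at 0.317 of the rate at which it is used up, each step taken net. The pair share of the starting material and target standing at 15.0 d gives 15.2% of target in this flask, where 15.4% stands, and 50.5% in the neighbour charged with 0.048 mM of precatalyst, whose best of 62.8% lies above the forecast's high end and which ends with 51.5% of target.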